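## Retrosynthetic overview

- Ring labels: A = benzene ring carrying the propenal; B = the dioxane fused to it (trans); C = central benzene ring; D = the dioxane fused to it (cis); E = catechol ring.
- Enabling feature: in ring D the oxygen of the CH2OH group stands 1,3 to the benzylic carbon C-2 (O–CH2–C-3–C-2), and the ring C oxygen para to ring B (O-1 of ring D) sits ortho to the ether oxygen on C-3. Ring D is therefore the ring-expanded isomer of a cis-2-aryl-3-aryloxyoxetane: the oxetane oxygen leaves C-2 as that phenol attacks and becomes the CH2OH oxygen.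
- Disconnections: both benzylic C–O bonds (O-1–C-2 of ring D and the corresponding bond of ring B) in one acid step from an oxetanyl bis-phenol; the two CH(aryl)–CH(O-aryl) bonds by two Evans syn-glycolate aldol reactions; the alkyl–O(aryl) bonds by phenol alkylation; the enal from an aryl nitrile by reduction and Wittig olefination.
- Order of ring formation: oxetane (temporary ring, which also masks the ring D hydroxymethyl group through five steps) → ring D by invertive ring expansion → ring B by cation capture under thermodynamic control, the last two in one flask.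
- Ring E carries mesylates until both dioxanes are closed (electron-poor aryl: the oxetane survives and opens without ionising); they are exchanged for silyl ethers at −78 °C and the catechol is freed last.

Key step: step 13

Remark (assumption): a cis ring D carrying a free 4-hydroxyphenyl group is taken to epimerise through a para-quinone methide in base or strong acid; the order of the last four steps follows from this.
Abbreviations: allyl = prop-2-en-1-yl; Ms = methanesulfonyl; Ts = 4-methylbenzenesulfonyl; TBS = tert-butyldimethylsilyl; Tf = trifluoromethanesulfonyl. All starting materials and reagents are catalogue compounds.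

## Route

Step 1
Reactants: 1 3,4-dihydroxybenzonitrile
Product: 2 4-(allyloxy)-3-hydroxybenzonitrile
Conditions: allyl bromide (1.05 equiv), NaHCO3, NaI (cat.), DMF, 40 °C
Reagents that add atoms: allyl bromide, C=CCBr
Why: Williamson etherification under weak base: only the hydroxyl para to the nitrile (the more acidic one) is ionised, so the allyl group should go selectively to O-4, the oxygen that later attacks the oxetane.

Step 2
Reactants: 2 4-(allyloxy)-3-hydroxybenzonitrile; 3 (4R)-4-benzyl-3-(chloroacetyl)-1,3-oxazolidin-2-one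
Product: 4 ring C glycolyl imide
Conditions: K2CO3, NaI (cat.), MeCN, 50 °C
Reagents that add atoms: none
Why: Williamson alkylation (iodide-catalysed SN2 at the α-chloro imide) of the remaining 3-hydroxyl installs the two-carbon glycolyl unit of ring D together with the Evans auxiliary; no stereocentre is formed.

Step 3
Reactants: 5 3,4-dihydroxybenzaldehyde
Product: 6 4-formyl-1,2-phenylene dimethanesulfonate
Conditions: MsCl (2.3 equiv), Et3N, CH2Cl2, 0 → 23 °C
Reagents that add atoms: methanesulfonyl chloride, CS(=O)(=O)Cl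
Why: O-sulfonylation of both phenols; the mesylates make ring E electron-poor, which later keeps the aryl oxetane from ionising, and they tolerate boron triflate, hydride and zerovalent palladium.

Step 4
Reactants: 4 ring C glycolyl imide; 6 4-formyl-1,2-phenylene dimethanesulfonate
Product: 8 (2R,3S)-syn-aldol adduct for ring D, via boron Z-enolate 7 (not isolated)
Conditions: n-Bu2BOTf (1.2 equiv), i-Pr2NEt (1.4 equiv), CH2Cl2, −78 → 0 °C; 6, −78 → 0 °C; pH 7 buffer, MeOH, 30% H2O2, 0 °C
Reagents that add atoms: none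
Why: Evans syn-aldol reaction of a glycolate imide: the Z-boron enolate adds through a closed chair transition state on the face remote from the benzyl group of the (R)-auxiliary, which should give the 2,3-syn (2R,3S) adduct, i.e. the threo pattern that becomes (1S,2S) after step 5.

Step 5
Reactants: 8 (2R,3S)-syn-aldol adduct for ring D
Product: 9 (1S,2S)-threo diol
Conditions: LiBH4 (2 equiv), MeOH (2 equiv), THF, 0 °C
Reagents that add atoms: none
Why: reductive removal of the N-acyl oxazolidinone with LiBH4 gives the primary alcohol and returns the auxiliary, while nitrile, aryl mesylates, allyl ether and both stereocentres are untouched.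

Step 6
Reactants: 9 (1S,2S)-threo diol
Product: 11 cis-(2S,3S)-oxetane nitrile, via primary tosylate 10 (not isolated)
Conditions: TsCl (1.1 equiv), Et3N, DMAP (cat.), CH2Cl2, 0 °C; then NaH (1.2 equiv), THF, 0 → 23 °C
Reagents that add atoms: none
Why: selective sulfonylation of the primary hydroxyl followed by intramolecular Williamson etherification (4-exo-tet) by the benzylic alkoxide; no bond at either stereocentre is broken, so the threo diol gives the cis-2-aryl-3-aryloxyoxetane, in which the future hydroxymethyl oxygen is stored as the leaving group on the benzylic carbon.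

Step 7
Reactants: 11 cis-(2S,3S)-oxetane nitrile
Product: 13 cis-(2S,3S)-oxetane aldehyde, via N-aluminated aldimine 12 (not isolated)
Conditions: i-Bu2AlH (1.3 equiv), CH2Cl2, −78 °C; aq. KNaC4H4O6 (potassium sodium tartrate), 0 → 23 °C
Reagents that add atoms: water, O
Why: partial reduction of the aryl nitrile by i-Bu2AlH to the aldimine and hydrolysis on work-up gives the aldehyde; the electron-poor aryl oxetane and the aryl mesylates are inert to the hydride at −78 °C.

Step 8
Reactants: 1 3,4-dihydroxybenzonitrile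
Product: 15 3-(allyloxy)-4-hydroxybenzonitrile, via disodium diphenoxide 14 (not isolated)
Conditions: NaH (2.2 equiv), DMSO, 23 °C; allyl bromide (1.0 equiv); 1 M HCl work-up
Reagents that add atoms: allyl bromide, C=CCBr
Why: Williamson etherification of the dianion: once both hydroxyls are deprotonated the 3-oxide, which is not conjugated with the nitrile and is the more nucleophilic, should take up the single equivalent of allyl bromide, the reverse of the selectivity of step 1.

Step 9
Reactants: 15 3-(allyloxy)-4-hydroxybenzonitrile; 3 (4R)-4-benzyl-3-(chloroacetyl)-1,3-oxazolidin-2-one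
Product: 16 ring A glycolyl imide
Conditions: K2CO3, NaI (cat.), MeCN, 50 °C
Reagents that add atoms: none
Why: Williamson alkylation as in step 2, now at the 4-hydroxyl, installs the glycolyl unit of ring B with its auxiliary; no stereocentre is formed.

Step 10
Reactants: 16 ring A glycolyl imide; 13 cis-(2S,3S)-oxetane aldehyde
Product: 18 (2R,3S)-syn-aldol adduct for ring B, via boron Z-enolate 17 (not isolated)
Conditions: n-Bu2BOTf (1.2 equiv), i-Pr2NEt (1.4 equiv), CH2Cl2, −78 → 0 °C; 13, −78 → −20 °C; pH 7 buffer, MeOH, 30% H2O2, 0 °C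
Reagents that add atoms: none
Why: Evans syn-aldol reaction as in step 4: the (R)-auxiliary fixes the aryloxy-bearing carbon in the configuration that is S in ring B, the benzylic carbinol formed with it is reset in step 13, and the amine-buffered boron enolate is a weak Lewis acid that is not expected to open the electron-poor aryl oxetane at low temperature.

Step 11
Reactants: 18 (2R,3S)-syn-aldol adduct for ring B
Product: 19 (1S,2S)-diol carrying the oxetane
Conditions: LiBH4 (2 equiv), MeOH (2 equiv), THF, 0 °C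
Reagents that add atoms: none
Why: reductive removal of the auxiliary with LiBH4 as in step 5; the oxetane is inert to borohydride.

Step 12
Reactants: 19 (1S,2S)-diol carrying the oxetane
Product: 20 oxetanyl bis-phenol
Conditions: Pd(PPh3)4 (5 mol %), morpholine (6 equiv), THF, 23 °C
Reagents that add atoms: none
Why: Tsuji–Trost-type deallylation: zerovalent palladium ionises both aryl allyl ethers and morpholine traps the allyl groups, which frees the ring C 4-hydroxyl and the ring A 3-hydroxyl under mildly basic conditions that leave oxetane, benzylic alcohol and mesylates intact.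

Step 13
Reactants: 20 oxetanyl bis-phenol
Product: 22 bis-benzodioxane nitrile (rings B and D closed), via ring D benzodioxane triol 21 (not isolated)
Conditions: BF3·OEt2 (20 mol %), 4 Å molecular sieves, CH2Cl2 (0.01 M), −40 → 0 °C
Reagents that add atoms: none
Why: Proposed new method: BF3 should bind the strained oxetane oxygen of 20, and the free ring C 4-hydroxyl should displace it at the benzylic oxetane carbon from the rear (6-exo-tet, SN2), which closes ring D, inverts that carbon from S to R and so places the aryl group cis to the hydroxymethyl group that the departing oxetane oxygen becomes; the closest known reaction types are the acid-catalysed intramolecular opening of 3-(2-hydroxyaryloxy)oxetanes to 2-(hydroxymethyl)-1,4-benzodioxanes and the invertive benzylic opening of 2-aryloxetanes by oxygen nucleophiles, here combined at a substituted, stereogenic benzylic carbon. In the same flask the benzylic alcohol on ring C, which stands para to an oxygen, should ionise to a para-quinone-methide-type cation that the ring A phenol captures (6-exo-trig) to close ring B, a known way to 2-aryl-3-(hydroxymethyl)benzodioxanes. The new ring D centre is controlled by stereospecific inversion of the oxetane carbon set in step 4, the new ring B centre by the thermodynamic preference for the trans, diequatorial dioxane, since this electron-rich benzylic ether can reopen and equilibrate. The selectivities needed are attack at the benzylic and not the methylene carbon of the oxetane and inversion without ionisation: the aryl group still stabilises a loose SN2 transition state at the benzylic carbon, while its two mesyloxy groups and the neighbouring aryloxy group prevent a free cation, so that ring D, once formed, does not epimerise under the conditions that equilibrate ring B; water is the only by-product.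

Step 14
Reactants: 22 bis-benzodioxane nitrile (rings B and D closed)
Product: 24 tetrakis-TBS nitrile, via tetralithium salt 23 (not isolated)
Conditions: LiN(i-Pr)2 (8 equiv), THF, −78 °C; then TBSOTf (6 equiv), −78 → −20 °C
Reagents that add atoms: tert-butyldimethylsilyl trifluoromethanesulfonate, CC(C)(C)[Si](C)(C)OS(=O)(=O)C(F)(F)F
Why: aryl mesylates are cleaved by lithium amide bases through α-deprotonation and loss of sulfene (E1cB), and the lithium phenoxides and alkoxides are silylated in the same flask, so that the 4-phenoxide para to the ring D benzylic ether exists only at −78 °C and should not open the cis ring through a quinone methide.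

Step 15
Reactants: 24 tetrakis-TBS nitrile
Product: 26 tetrakis-TBS aldehyde, via N-aluminated aldimine 25 (not isolated)
Conditions: i-Bu2AlH (1.5 equiv), CH2Cl2, −78 °C; aq. KNaC4H4O6, 0 → 23 °C
Reagents that add atoms: water, O
Why: partial reduction of the nitrile to the aldimine with i-Bu2AlH and hydrolysis on work-up, as in step 7; silyl ethers and both dioxane rings are inert.

Step 16
Reactants: 26 tetrakis-TBS aldehyde; 27 (triphenylphosphoranylidene)acetaldehyde
Product: 28 tetrakis-TBS (E)-enal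
Conditions: 27 (1.3 equiv), toluene, 80 °C
Reagents that add atoms: none
Why: Wittig olefination with a formyl-stabilised ylide, which is E-selective, delivers the two-carbon enal in one step; nothing basic enough to touch the stereocentres is present.

Step 17
Reactants: 28 tetrakis-TBS (E)-enal
Product: 29 CNP0302404.1
Conditions: HF·pyridine, pyridine, THF, 0 → 23 °C
Reagents that add atoms: none
Why: fluoride-mediated cleavage of the two aryl and two primary silyl ethers under pyridine-buffered, non-basic conditions frees the catechol and both hydroxymethyl groups last, so the cis ring D with its para-hydroxyphenyl group never meets base or strong acid; the enal is inert.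

## Compound list

1 | 3,4-dihydroxybenzonitrile | N#Cc1ccc(O)c(O)c1 | starting material
2 | 4-(allyloxy)-3-hydroxybenzonitrile | N#Cc1ccc(OCC=C)c(O)c1 | intermediate
3 | (4R)-4-benzyl-3-(chloroacetyl)-1,3-oxazolidin-2-one | O=C(CCl)N1C(=O)OC[C@H]1Cc1ccccc1 | starting material
4 | (4R)-3-{[2-(allyloxy)-5-cyanophenoxy]acetyl}-4-benzyl-1,3-oxazolidin-2-one | N#Cc1ccc(OCC=C)c(OCC(=O)N2C(=O)OC[C@H]2Cc2ccccc2)c1 | intermediate
5 | 3,4-dihydroxybenzaldehyde | O=Cc1ccc(O)c(O)c1 | starting material
6 | 4-formyl-1,2-phenylene dimethanesulfonate | O=Cc1ccc(OS(C)(=O)=O)c(OS(C)(=O)=O)c1 | intermediate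
7 | dibutylboron (Z)-enolate of 4 (not isolated) | CCCCB(CCCC)O/C(N1C(=O)OC[C@H]1Cc1ccccc1)=C\Oc1cc(C#N)ccc1OCC=C | intermediate
8 | (4R)-3-[(2R,3S)-2-[2-(allyloxy)-5-cyanophenoxy]-3-[3,4-bis(mesyloxy)phenyl]-3-hydroxypropanoyl]-4-benzyl-1,3-oxazolidin-2-one | O=C(N1C(=O)OC[C@H]1Cc1ccccc1)[C@H](Oc1cc(C#N)ccc1OCC=C)[C@@H](O)c1ccc(OS(C)(=O)=O)c(OS(C)(=O)=O)c1 | intermediate
9 | 4-(allyloxy)-3-{[(1S,2S)-1-[3,4-bis(mesyloxy)phenyl]-1,3-dihydroxypropan-2-yl]oxy}benzonitrile | OC[C@H](Oc1cc(C#N)ccc1OCC=C)[C@@H](O)c1ccc(OS(C)(=O)=O)c(OS(C)(=O)=O)c1 | intermediate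
10 | primary 4-methylbenzenesulfonate of 9 (not isolated) | Cc1ccc(cc1)S(=O)(=O)OC[C@H](Oc1cc(C#N)ccc1OCC=C)[C@@H](O)c1ccc(OS(C)(=O)=O)c(OS(C)(=O)=O)c1 | intermediate
11 | 4-(allyloxy)-3-{[(2S,3S)-2-[3,4-bis(mesyloxy)phenyl]oxetan-3-yl]oxy}benzonitrile (cis-oxetane) | N#Cc1ccc(OCC=C)c(O[C@H]2CO[C@H]2c2ccc(OS(C)(=O)=O)c(OS(C)(=O)=O)c2)c1 | intermediate
12 | N-(diisobutylalumanyl)aldimine from 11 (not isolated) | CC(C)C[Al](CC(C)C)N=Cc1ccc(OCC=C)c(O[C@H]2CO[C@H]2c2ccc(OS(C)(=O)=O)c(OS(C)(=O)=O)c2)c1 | intermediate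
13 | 4-(allyloxy)-3-{[(2S,3S)-2-[3,4-bis(mesyloxy)phenyl]oxetan-3-yl]oxy}benzaldehyde | O=Cc1ccc(OCC=C)c(O[C@H]2CO[C@H]2c2ccc(OS(C)(=O)=O)c(OS(C)(=O)=O)c2)c1 | intermediate
14 | disodium 4-cyanobenzene-1,2-diolate (not isolated) | [Na+].[Na+].N#Cc1ccc([O-])c([O-])c1 | intermediate
15 | 3-(allyloxy)-4-hydroxybenzonitrile | N#Cc1ccc(O)c(OCC=C)c1 | intermediate
16 | (4R)-3-{[2-(allyloxy)-4-cyanophenoxy]acetyl}-4-benzyl-1,3-oxazolidin-2-one | N#Cc1ccc(OCC(=O)N2C(=O)OC[C@H]2Cc2ccccc2)c(OCC=C)c1 | intermediate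
17 | dibutylboron (Z)-enolate of 16 (not isolated) | CCCCB(CCCC)O/C(N1C(=O)OC[C@H]1Cc1ccccc1)=C\Oc1ccc(C#N)cc1OCC=C | intermediate
18 | (4R)-3-[(2R,3S)-2-[2-(allyloxy)-4-cyanophenoxy]-3-hydroxy-3-(4-(allyloxy)-3-{[(2S,3S)-2-[3,4-bis(mesyloxy)phenyl]oxetan-3-yl]oxy}phenyl)propanoyl]-4-benzyl-1,3-oxazolidin-2-one | O=C(N1C(=O)OC[C@H]1Cc1ccccc1)[C@H](Oc1ccc(C#N)cc1OCC=C)[C@@H](O)c1ccc(OCC=C)c(O[C@H]2CO[C@H]2c2ccc(OS(C)(=O)=O)c(OS(C)(=O)=O)c2)c1 | intermediate
19 | 3-(allyloxy)-4-{[(1S,2S)-1-(4-(allyloxy)-3-{[(2S,3S)-2-[3,4-bis(mesyloxy)phenyl]oxetan-3-yl]oxy}phenyl)-1,3-dihydroxypropan-2-yl]oxy}benzonitrile | OC[C@H](Oc1ccc(C#N)cc1OCC=C)[C@@H](O)c1ccc(OCC=C)c(O[C@H]2CO[C@H]2c2ccc(OS(C)(=O)=O)c(OS(C)(=O)=O)c2)c1 | intermediate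
20 | 4-{[(1S,2S)-1,3-dihydroxy-1-(4-hydroxy-3-{[(2S,3S)-2-[3,4-bis(mesyloxy)phenyl]oxetan-3-yl]oxy}phenyl)propan-2-yl]oxy}-3-hydroxybenzonitrile | OC[C@H](Oc1ccc(C#N)cc1O)[C@@H](O)c1ccc(O)c(O[C@H]2CO[C@H]2c2ccc(OS(C)(=O)=O)c(OS(C)(=O)=O)c2)c1 | intermediate
21 | 4-{[(1S,2S)-1-[(2R,3S)-2-[3,4-bis(mesyloxy)phenyl]-3-(hydroxymethyl)-2,3-dihydro-1,4-benzodioxin-6-yl]-1,3-dihydroxypropan-2-yl]oxy}-3-hydroxybenzonitrile (not isolated) | OC[C@H](Oc1ccc(C#N)cc1O)[C@@H](O)c1ccc2c(c1)O[C@@H](CO)[C@@H](c1ccc(OS(C)(=O)=O)c(OS(C)(=O)=O)c1)O2 | intermediate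
22 | (2S,3S)-3-[(2R,3S)-2-[3,4-bis(mesyloxy)phenyl]-3-(hydroxymethyl)-2,3-dihydro-1,4-benzodioxin-6-yl]-2-(hydroxymethyl)-2,3-dihydro-1,4-benzodioxine-6-carbonitrile | N#Cc1ccc2c(c1)O[C@@H](c1ccc3c(c1)O[C@@H](CO)[C@@H](c1ccc(OS(C)(=O)=O)c(OS(C)(=O)=O)c1)O3)[C@H](CO)O2 | intermediate
23 | tetralithium salt of demesylated 22: two alkoxides and two phenoxides (not isolated) | [Li+].[Li+].[Li+].[Li+].N#Cc1ccc2c(c1)O[C@@H](c1ccc3c(c1)O[C@@H](C[O-])[C@@H](c1ccc([O-])c([O-])c1)O3)[C@H](C[O-])O2 | intermediate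
24 | (2S,3S)-3-[(2R,3S)-2-[3,4-bis(TBSO)phenyl]-3-(TBSO-methyl)-2,3-dihydro-1,4-benzodioxin-6-yl]-2-(TBSO-methyl)-2,3-dihydro-1,4-benzodioxine-6-carbonitrile | N#Cc1ccc2c(c1)O[C@@H](c1ccc3c(c1)O[C@@H](CO[Si](C)(C)C(C)(C)C)[C@@H](c1ccc(O[Si](C)(C)C(C)(C)C)c(O[Si](C)(C)C(C)(C)C)c1)O3)[C@H](CO[Si](C)(C)C(C)(C)C)O2 | intermediate
25 | N-(diisobutylalumanyl)aldimine from 24 (not isolated) | CC(C)C[Al](CC(C)C)N=Cc1ccc2c(c1)O[C@@H](c1ccc3c(c1)O[C@@H](CO[Si](C)(C)C(C)(C)C)[C@@H](c1ccc(O[Si](C)(C)C(C)(C)C)c(O[Si](C)(C)C(C)(C)C)c1)O3)[C@H](CO[Si](C)(C)C(C)(C)C)O2 | intermediate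
26 | (2S,3S)-3-[(2R,3S)-2-[3,4-bis(TBSO)phenyl]-3-(TBSO-methyl)-2,3-dihydro-1,4-benzodioxin-6-yl]-2-(TBSO-methyl)-2,3-dihydro-1,4-benzodioxine-6-carbaldehyde | O=Cc1ccc2c(c1)O[C@@H](c1ccc3c(c1)O[C@@H](CO[Si](C)(C)C(C)(C)C)[C@@H](c1ccc(O[Si](C)(C)C(C)(C)C)c(O[Si](C)(C)C(C)(C)C)c1)O3)[C@H](CO[Si](C)(C)C(C)(C)C)O2 | intermediate
27 | (triphenylphosphoranylidene)acetaldehyde | O=CC=P(c1ccccc1)(c1ccccc1)c1ccccc1 | starting material
28 | (2E)-3-[(2S,3S)-3-[(2R,3S)-2-[3,4-bis(TBSO)phenyl]-3-(TBSO-methyl)-2,3-dihydro-1,4-benzodioxin-6-yl]-2-(TBSO-methyl)-2,3-dihydro-1,4-benzodioxin-6-yl]prop-2-enal | O=C/C=C/c1ccc2c(c1)O[C@@H](c1ccc3c(c1)O[C@@H](CO[Si](C)(C)C(C)(C)C)[C@@H](c1ccc(O[Si](C)(C)C(C)(C)C)c(O[Si](C)(C)C(C)(C)C)c1)O3)[C@H](CO[Si](C)(C)C(C)(C)C)O2 | intermediate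
29 | CNP0302404.1, (2E)-3-[(2S,3S)-3-[(2R,3S)-2-(3,4-dihydroxyphenyl)-3-(hydroxymethyl)-2,3-dihydro-1,4-benzodioxin-6-yl]-2-(hydroxymethyl)-2,3-dihydro-1,4-benzodioxin-6-yl]prop-2-enal | O=C/C=C/c1ccc2c(c1)O[C@@H](c1ccc3c(c1)O[C@@H](CO)[C@@H](c1ccc(O)c(O)c1)O3)[C@H](CO)O2 | target

## Step count and risks

Total step count: 17. Longest linear sequence: 14 steps (1, 2, 4–7, 10–17).

**(1) Step 13 (proposed new method).** What may go wrong: attack of the phenol at the methylene carbon of the oxetane in place of the benzylic carbon, partial ionisation at the benzylic carbon with loss of the cis relationship, or interference between the two ring closures. The fallback uses known chemistry only, sets out from 9 and returns to the route at 24. The primary hydroxyl of 9 would be silylated (TBSCl, imidazole, DMF, 0 °C) to give silyl ether F1. Deallylation (Pd(PPh3)4, morpholine) would give phenol F2. Mitsunobu etherification (PPh3, DIAD, THF, 0 °C) would close ring D with inversion at the benzylic carbinol to give cis-benzodioxane nitrile F3. Reduction with i-Bu2AlH would give aldehyde F4; the aldol reaction of step 10 with enolate 17 would give aldol adduct F5; LiBH4 would give diol F6; deallylation would give phenol F7. Catalytic BF3·OEt2 would then close ring B alone (trans, thermodynamic) to give mono-silylated bis-benzodioxane F8. The conditions of step 14 would silylate the last hydroxyl and exchange the mesylates, which gives 24.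

**(2) Step 6.** What may go wrong: Grob-type fragmentation of the alkoxide–tosylate (back to an aryl aldehyde and an aryl vinyl ether) or sulfonyl transfer from the aryl mesylates to the alkoxide, in place of the 4-exo-tet closure. The fallback sets out from 2 and 6 and returns at 11. O-Vinylation of 2 (2,4,6-trivinylcyclotriboroxane–pyridine complex, Cu(OAc)2, pyridine, CH2Cl2, air, 23 °C) would give aryl vinyl ether F9. Paternò–Büchi photocycloaddition of 6 to it (hν ≥ 300 nm, MeCN) should join the carbonyl oxygen to the terminal CH2 and, through the triplet 1,4-biradical, favour the cis-oxetane. This forms as the racemate, and preparative chromatography on a chiral stationary phase would deliver 11 and remove ent-oxetane F10.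

**(3) Step 14.** What may go wrong: addition of the amide base to the nitrile or metalation of ring A next to it, and incomplete trapping of the phenoxides before warming. The fallback sets out from 22 and returns at 26. The nitrile would be reduced first (i-Bu2AlH, 5 equiv, CH2Cl2/THF, −78 °C) to give aldehyde F11. Acetalisation (HC(OMe)3, MeOH, pyridinium 4-methylbenzenesulfonate cat.) would give dimethyl acetal F12. The mesylate-to-silyl exchange (LiN(i-Pr)2, THF, −78 °C; TBSOTf) on this nitrile-free substrate would give silylated acetal F13. Mild hydrolysis (pyridinium 4-methylbenzenesulfonate, acetone/H2O, 23 °C) would give 26.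

Further compounds

F1 | step 13 | primary TBS ether of 9 | CC(C)(C)[Si](C)(C)OC[C@H](Oc1cc(C#N)ccc1OCC=C)[C@@H](O)c1ccc(OS(C)(=O)=O)c(OS(C)(=O)=O)c1
F2 | step 13 | deallylated phenol of F1 | CC(C)(C)[Si](C)(C)OC[C@H](Oc1cc(C#N)ccc1O)[C@@H](O)c1ccc(OS(C)(=O)=O)c(OS(C)(=O)=O)c1
F3 | step 13 | (2R,3S)-2-[3,4-bis(mesyloxy)phenyl]-3-(TBSO-methyl)-2,3-dihydro-1,4-benzodioxine-6-carbonitrile | N#Cc1ccc2c(c1)O[C@@H](CO[Si](C)(C)C(C)(C)C)[C@@H](c1ccc(OS(C)(=O)=O)c(OS(C)(=O)=O)c1)O2
F4 | step 13 | (2R,3S)-2-[3,4-bis(mesyloxy)phenyl]-3-(TBSO-methyl)-2,3-dihydro-1,4-benzodioxine-6-carbaldehyde | O=Cc1ccc2c(c1)O[C@@H](CO[Si](C)(C)C(C)(C)C)[C@@H](c1ccc(OS(C)(=O)=O)c(OS(C)(=O)=O)c1)O2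
F5 | step 13 | (2R,3S)-syn-aldol adduct of 16 with F4 | O=C(N1C(=O)OC[C@H]1Cc1ccccc1)[C@H](Oc1ccc(C#N)cc1OCC=C)[C@@H](O)c1ccc2c(c1)O[C@@H](CO[Si](C)(C)C(C)(C)C)[C@@H](c1ccc(OS(C)(=O)=O)c(OS(C)(=O)=O)c1)O2
F6 | step 13 | (1S,2S)-diol from F5 | OC[C@H](Oc1ccc(C#N)cc1OCC=C)[C@@H](O)c1ccc2c(c1)O[C@@H](CO[Si](C)(C)C(C)(C)C)[C@@H](c1ccc(OS(C)(=O)=O)c(OS(C)(=O)=O)c1)O2
F7 | step 13 | deallylated phenol of F6 | OC[C@H](Oc1ccc(C#N)cc1O)[C@@H](O)c1ccc2c(c1)O[C@@H](CO[Si](C)(C)C(C)(C)C)[C@@H](c1ccc(OS(C)(=O)=O)c(OS(C)(=O)=O)c1)O2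
F8 | step 13 | 22 with the ring D hydroxymethyl group as TBS ether | N#Cc1ccc2c(c1)O[C@@H](c1ccc3c(c1)O[C@@H](CO[Si](C)(C)C(C)(C)C)[C@@H](c1ccc(OS(C)(=O)=O)c(OS(C)(=O)=O)c1)O3)[C@H](CO)O2
F9 | step 6 | 4-(allyloxy)-3-(vinyloxy)benzonitrile | N#Cc1ccc(OCC=C)c(OC=C)c1
F10 | step 6 | 4-(allyloxy)-3-{[(2R,3R)-2-[3,4-bis(mesyloxy)phenyl]oxetan-3-yl]oxy}benzonitrile (mirror image of 11) | N#Cc1ccc(OCC=C)c(O[C@@H]2CO[C@@H]2c2ccc(OS(C)(=O)=O)c(OS(C)(=O)=O)c2)c1
F11 | step 14 | aldehyde corresponding to nitrile 22 | O=Cc1ccc2c(c1)O[C@@H](c1ccc3c(c1)O[C@@H](CO)[C@@H](c1ccc(OS(C)(=O)=O)c(OS(C)(=O)=O)c1)O3)[C@H](CO)O2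
F12 | step 14 | dimethyl acetal of F11 | COC(OC)c1ccc2c(c1)O[C@@H](c1ccc3c(c1)O[C@@H](CO)[C@@H](c1ccc(OS(C)(=O)=O)c(OS(C)(=O)=O)c1)O3)[C@H](CO)O2
F13 | step 14 | dimethyl acetal of 26 | COC(OC)c1ccc2c(c1)O[C@@H](c1ccc3c(c1)O[C@@H](CO[Si](C)(C)C(C)(C)C)[C@@H](c1ccc(O[Si](C)(C)C(C)(C)C)c(O[Si](C)(C)C(C)(C)C)c1)O3)[C@H](CO[Si](C)(C)C(C)(C)C)O2
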